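**Retrosynthetic overview**

1. Wailupemycin F ⇐ its tris-ether (benzyl on O8 and on the pyranone oxygen, (S)-1-phenylethyl on O3) by one hydrogenolysis; the tris-ether ⇐ an open-chain o-methylaryl (E)-β-alkoxyvinyl ketone by closing the cyclohexanone ring through C3–C4 (LDA: lateral deprotonation, then 6π-electrocyclisation = 6-endo Michael), which also sets C3.
2. Enabling feature: on the benzene ring the C4 methyl carbon (on C4a) is ortho to the C1 ketone (on C8a), so it is a vinylogous α-carbon. Its anion is an o-quinodimethane enolate in which C4=C4a–C8a=C1–C2=C3 is a hexatriene with C4 and C3 at its ends; the peri C8 ether oxygen chelates Li and turns the enone arm toward C4.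
3. The alkoxyvinyl ketone ⇐ aryl methyl ketone (Claisen formylation, enol tosylate, exchange with (S)-1-phenylethanol); the 4-oxygenated 2-pyranone ⇐ aryl carboxylic acid + dioxinone (acylketene cyclisation).
4. The pentasubstituted benzene ⇐ tert-butyl benzoylacetate + acetaldehyde + acetylacetone (Knoevenagel, Michael/aldol condensation, DDQ aromatisation); this fixes the substitution pattern without a regiochemical choice.
5. Order of ring formation: benzene ring, then pyranone ring, then cyclohexanone ring (key step).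

Key step: step 12

Remark: tert-butyl 3-oxo-3-phenylpropanoate is taken as a catalogue compound, and the two aryl–aryl axes are assumed to rotate freely, so that C3 is the only stereogenic element to control.

**Route**

Step 1
Reactants: 1 tert-butyl 3-oxo-3-phenylpropanoate; 2 acetaldehyde (excess)
Product: 3 tert-butyl 2-benzoylbut-2-enoate (E/Z mixture)
Conditions: piperidine (5 mol %), AcOH (5 mol %), 4 Å MS, CH2Cl2, −10 to 0 °C
Reagents that add atoms: none
Why: Knoevenagel condensation of the doubly activated methylene with the aldehyde (excess aldehyde and low temperature hold back the bis-adduct); the alkene geometry is irrelevant because both isomers converge in step 2.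

Step 2
Reactants: 3 tert-butyl 2-benzoylbut-2-enoate; 4 pentane-2,4-dione
Product: 7 tert-butyl 3-acetyl-2-methyl-4-oxo-6-phenylcyclohex-5-ene-1-carboxylate (diastereomer mixture), via Michael adduct 5 (not isolated), via cyclic aldol 6 (not isolated)
Conditions: pyrrolidine (20 mol %), AcOH (20 mol %), 4 Å MS, MeCN, rt then 60 °C
Reagents that add atoms: none
Why: Amine-catalysed Michael addition of the 1,3-diketone to the alkylidene β-keto ester, then a Robinson-type intramolecular aldol condensation in which an acetyl CH3 attacks the benzoyl carbonyl (the only six-membered closure available) and water is lost; the sp3 stereocentres are left uncontrolled because all become sp2 in step 3.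

Step 3
Reactants: 7 tert-butyl 3-acetyl-2-methyl-4-oxo-6-phenylcyclohex-5-ene-1-carboxylate
Product: 8 tert-butyl 3-acetyl-4-hydroxy-2-methyl-6-phenylbenzoate
Conditions: DDQ (1.2 equiv), 1,4-dioxane, 90 °C
Reagents that add atoms: none
Why: Dehydrogenative aromatisation of an enolised 2-acylcyclohexenone with DDQ (hydride abstraction, then proton loss), driven by formation of the hydrogen-bonded o-hydroxyacetophenone.

Step 4
Reactants: 8 tert-butyl 3-acetyl-4-hydroxy-2-methyl-6-phenylbenzoate
Product: 9 tert-butyl 3-acetyl-4-(benzyloxy)-2-methyl-6-phenylbenzoate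
Conditions: BnBr, K2CO3, DMF, 60 °C
Reagents that add atoms: benzyl bromide, BrCc1ccccc1
Why: Williamson ether synthesis on the phenoxide; the chelated, hindered phenol needs DMF and mild heating, and no other site is alkylated under these conditions.

Step 5
Reactants: 9 tert-butyl 3-acetyl-4-(benzyloxy)-2-methyl-6-phenylbenzoate
Product: 10 3-acetyl-4-(benzyloxy)-2-methyl-6-phenylbenzoic acid
Conditions: TFA/CH2Cl2 (1:3), 0 °C to rt
Reagents that add atoms: none
Why: Acidolysis of the tert-butyl ester (E1 loss of isobutene) frees the di-ortho-substituted acid without a hydrolysis step, while the benzyl ether and the ketone are stable to TFA at room temperature.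

Step 6
Reactants: 10 3-acetyl-4-(benzyloxy)-2-methyl-6-phenylbenzoic acid; 11 2,2,6-trimethyl-4H-1,3-dioxin-4-one (2.2 equiv)
Product: 13 6-{2-[3-acetyl-4-(benzyloxy)-2-methyl-6-phenylphenyl]-2-oxoethyl}-2,2-dimethyl-4H-1,3-dioxin-4-one, via acid chloride 12 (not isolated)
Conditions: (COCl)2, cat. DMF, CH2Cl2, 0 °C to rt, evaporate; then add to 11 + LiHMDS (2.2 equiv), THF, −78 to −40 °C; aq. HCl
Reagents that add atoms: none
Why: Acid chloride formation followed by γ-selective C-acylation of the lithium dienolate of the dioxinone (vinylogous Claisen condensation); the second equivalent of dienolate takes up the acidic proton of the new β-diketone, and the twisted, hindered acetyl group should be neither attacked nor enolised at −78 °C.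

Step 7
Reactants: 13 6-{2-[3-acetyl-4-(benzyloxy)-2-methyl-6-phenylphenyl]-2-oxoethyl}-2,2-dimethyl-4H-1,3-dioxin-4-one
Product: 15 6-[3-acetyl-4-(benzyloxy)-2-methyl-6-phenylphenyl]-4-hydroxy-2H-pyran-2-one, via acylketene 14 (not isolated)
Conditions: toluene, 110 °C
Reagents that add atoms: none
Why: Thermal retro-[4+2] loss of acetone gives the acylketene, which is captured by the enol oxygen of the neighbouring aryl ketone (6π-oxa-electrocyclisation/lactonisation) to give the 4-hydroxy-2-pyranone.

Step 8
Reactants: 15 6-[3-acetyl-4-(benzyloxy)-2-methyl-6-phenylphenyl]-4-hydroxy-2H-pyran-2-one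
Product: 16 6-[3-acetyl-4-(benzyloxy)-2-methyl-6-phenylphenyl]-4-(benzyloxy)-2H-pyran-2-one
Conditions: BnBr, K2CO3, DMF, rt
Reagents that add atoms: benzyl bromide, BrCc1ccccc1
Why: O-Alkylation of the vinylogous carboxylate (pKa about 5) at O4, the standard route to 4-alkoxy-2-pyranones; the weak base leaves the methyl ketone untouched.

Step 9
Reactants: 16 6-[3-acetyl-4-(benzyloxy)-2-methyl-6-phenylphenyl]-4-(benzyloxy)-2H-pyran-2-one
Product: 17 4-(benzyloxy)-6-{4-(benzyloxy)-3-[(2Z)-3-hydroxyprop-2-enoyl]-2-methyl-6-phenylphenyl}-2H-pyran-2-one (chelated enol of the β-keto aldehyde)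
Conditions: LiHMDS (1.2 equiv), THF, −78 °C; CF3CH2OCHO, −78 to 0 °C; aq. HCl
Reagents that add atoms: 2,2,2-trifluoroethyl formate, O=COCC(F)(F)F
Why: Crossed Claisen condensation (formylation) of the kinetic lithium enolate of the methyl ketone with an activated formate, made irreversible because the product is held as its chelated enolate; at −78 °C the silylamide should not add to the pyranone.

Step 10
Reactants: 17 4-(benzyloxy)-6-{4-(benzyloxy)-3-[(2Z)-3-hydroxyprop-2-enoyl]-2-methyl-6-phenylphenyl}-2H-pyran-2-one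
Product: 18 4-(benzyloxy)-6-{4-(benzyloxy)-2-methyl-6-phenyl-3-[(2E)-3-(tosyloxy)prop-2-enoyl]phenyl}-2H-pyran-2-one
Conditions: TsCl, Et3N, CH2Cl2, 0 °C
Reagents that add atoms: 4-methylbenzenesulfonyl chloride, Cc1ccc(cc1)S(Cl)(=O)=O
Why: O-Sulfonylation of the enol at the less hindered, aldehyde-derived oxygen turns C3 into a vinylogous sulfonate ester ready for addition–elimination.

Step 11
Reactants: 18 4-(benzyloxy)-6-{4-(benzyloxy)-2-methyl-6-phenyl-3-[(2E)-3-(tosyloxy)prop-2-enoyl]phenyl}-2H-pyran-2-one; 19 (S)-1-phenylethanol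
Product: 20 4-(benzyloxy)-6-{4-(benzyloxy)-2-methyl-6-phenyl-3-[(2E)-3-{[(1S)-1-phenylethyl]oxy}prop-2-enoyl]phenyl}-2H-pyran-2-one
Conditions: DABCO (20 mol %), Et3N (1.5 equiv), CH2Cl2, rt
Reagents that add atoms: none
Why: Nucleophilic vinylic substitution by addition–elimination (DABCO adds to C3 and expels tosylate, the alcohol then displaces DABCO) should give the thermodynamic E enol ether; the C–O bond of the alcohol is not broken, so its S configuration is retained.

Step 12
Reactants: 20 4-(benzyloxy)-6-{4-(benzyloxy)-2-methyl-6-phenyl-3-[(2E)-3-{[(1S)-1-phenylethyl]oxy}prop-2-enoyl]phenyl}-2H-pyran-2-one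
Product: 23 (3S)-8-(benzyloxy)-5-[4-(benzyloxy)-2-oxo-2H-pyran-6-yl]-6-phenyl-3-{[(1S)-1-phenylethyl]oxy}-3,4-dihydronaphthalen-1(2H)-one, via lithium o-quinodimethane dienolate 21 (not isolated), via lithium enolate 22 (not isolated)
Conditions: LDA (1.2 equiv), THF, −78 °C, inverse addition; AcOH, −78 °C
Reagents that add atoms: none
Why: Proposed new method: LDA removes a proton from the C4 methyl group, the only C–H conjugated (through C4a=C8a) with the C1 carbonyl, to give the lithium 2-oxido-o-quinodimethane 21, in which Li bridges O1 and the peri C8 benzyloxy oxygen and so turns the alkoxyvinyl arm toward C4. The hexatriene C4=C4a–C8a=C1–C2=C3 should then close by thermal disrotatory 6π-electrocyclisation, equivalent to a 6-endo-trig intramolecular Michael addition, which forms C3–C4, restores the benzene ring and gives lithium enolate 22; acetic acid at −78 °C protonates 22 before the alkoxide can leave by E1cB. The closest known reaction type is the lateral-lithiation annulation of o-methylaryl β-amino- or β-alkoxyvinyl ketones and ynones to 1-naphthols, together with the Michael step of the Staunton–Weinreb annulation; what is new is stopping at the dihydro stage and steering the face with an ether auxiliary. C3 is the only new stereocentre and is controlled by the (S)-1-phenylethyl group on O3: in the s-cis enol ether conformer with the carbinol C–H eclipsing the O–C3 bond the phenyl ring covers the Re face of C3, so C4 should bond to the Si face and give 3S. The step needs facial selectivity, for which the auxiliary and the low temperature are responsible (the 3R epimer would be a separable diastereomer), and chemoselectivity, which rests on 20 having no enolisable α-C–H, on the inertness of the benzyl ether and pyranone C–H bonds toward LDA at −78 °C and on the cold acidic quench.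

Step 13
Reactants: 23 (3S)-8-(benzyloxy)-5-[4-(benzyloxy)-2-oxo-2H-pyran-6-yl]-6-phenyl-3-{[(1S)-1-phenylethyl]oxy}-3,4-dihydronaphthalen-1(2H)-one
Product: 24 wailupemycin F, (3S)-3,8-dihydroxy-5-(4-hydroxy-2-oxo-2H-pyran-6-yl)-6-phenyl-3,4-dihydronaphthalen-1(2H)-one
Conditions: H2 (1–3 atm), 20 % Pd(OH)2/C, EtOAc, rt
Reagents that add atoms: none
Why: Palladium-catalysed hydrogenolysis of the three benzylic C–O bonds under neutral conditions should release the three hydroxyl groups in one operation without touching the C3–O bond, so the 3S centre is retained.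

**Compound list**

1 | tert-butyl 3-oxo-3-phenylpropanoate | O=C(CC(=O)OC(C)(C)C)c1ccccc1 | starting material
2 | acetaldehyde | CC=O | starting material
3 | tert-butyl 2-benzoylbut-2-enoate (E/Z mixture) | CC=C(C(=O)c1ccccc1)C(=O)OC(C)(C)C | intermediate
4 | pentane-2,4-dione | CC(=O)CC(C)=O | starting material
5 | tert-butyl 4-acetyl-2-benzoyl-3-methyl-5-oxohexanoate (Michael adduct, diastereomer mixture) | CC(C(C(C)=O)C(C)=O)C(C(=O)c1ccccc1)C(=O)OC(C)(C)C | intermediate (not isolated)
6 | tert-butyl 3-acetyl-6-hydroxy-2-methyl-4-oxo-6-phenylcyclohexane-1-carboxylate (cyclic aldol, diastereomer mixture) | CC(=O)C1C(C)C(C(=O)OC(C)(C)C)C(O)(c2ccccc2)CC1=O | intermediate (not isolated)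
7 | tert-butyl 3-acetyl-2-methyl-4-oxo-6-phenylcyclohex-5-ene-1-carboxylate (diastereomer mixture) | CC(=O)C1C(C)C(C(=O)OC(C)(C)C)C(c2ccccc2)=CC1=O | intermediate
8 | tert-butyl 3-acetyl-4-hydroxy-2-methyl-6-phenylbenzoate | CC(=O)c1c(C)c(C(=O)OC(C)(C)C)c(-c2ccccc2)cc1O | intermediate
9 | tert-butyl 3-acetyl-4-(benzyloxy)-2-methyl-6-phenylbenzoate | CC(=O)c1c(C)c(C(=O)OC(C)(C)C)c(-c2ccccc2)cc1OCc1ccccc1 | intermediate
10 | 3-acetyl-4-(benzyloxy)-2-methyl-6-phenylbenzoic acid | CC(=O)c1c(C)c(C(=O)O)c(-c2ccccc2)cc1OCc1ccccc1 | intermediate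
11 | 2,2,6-trimethyl-4H-1,3-dioxin-4-one | CC1=CC(=O)OC(C)(C)O1 | starting material
12 | 3-acetyl-4-(benzyloxy)-2-methyl-6-phenylbenzoyl chloride | CC(=O)c1c(C)c(C(Cl)=O)c(-c2ccccc2)cc1OCc1ccccc1 | intermediate (not isolated)
13 | 6-{2-[3-acetyl-4-(benzyloxy)-2-methyl-6-phenylphenyl]-2-oxoethyl}-2,2-dimethyl-4H-1,3-dioxin-4-one | CC(=O)c1c(C)c(C(=O)CC2=CC(=O)OC(C)(C)O2)c(-c2ccccc2)cc1OCc1ccccc1 | intermediate
14 | 5-[3-acetyl-4-(benzyloxy)-2-methyl-6-phenylphenyl]-3,5-dioxopent-1-en-1-one (acylketene) | CC(=O)c1c(C)c(C(=O)CC(=O)C=C=O)c(-c2ccccc2)cc1OCc1ccccc1 | intermediate (not isolated)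
15 | 6-[3-acetyl-4-(benzyloxy)-2-methyl-6-phenylphenyl]-4-hydroxy-2H-pyran-2-one | CC(=O)c1c(C)c(-c2cc(O)cc(=O)o2)c(-c2ccccc2)cc1OCc1ccccc1 | intermediate
16 | 6-[3-acetyl-4-(benzyloxy)-2-methyl-6-phenylphenyl]-4-(benzyloxy)-2H-pyran-2-one | CC(=O)c1c(C)c(-c2cc(OCc3ccccc3)cc(=O)o2)c(-c2ccccc2)cc1OCc1ccccc1 | intermediate
17 | 4-(benzyloxy)-6-{4-(benzyloxy)-3-[(2Z)-3-hydroxyprop-2-enoyl]-2-methyl-6-phenylphenyl}-2H-pyran-2-one | O/C=C\C(=O)c1c(C)c(-c2cc(OCc3ccccc3)cc(=O)o2)c(-c2ccccc2)cc1OCc1ccccc1 | intermediate
18 | 4-(benzyloxy)-6-{4-(benzyloxy)-2-methyl-6-phenyl-3-[(2E)-3-(tosyloxy)prop-2-enoyl]phenyl}-2H-pyran-2-one | Cc1ccc(cc1)S(=O)(=O)O/C=C/C(=O)c1c(C)c(-c2cc(OCc3ccccc3)cc(=O)o2)c(-c2ccccc2)cc1OCc1ccccc1 | intermediate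
19 | (S)-1-phenylethanol | C[C@H](O)c1ccccc1 | starting material
20 | 4-(benzyloxy)-6-{4-(benzyloxy)-2-methyl-6-phenyl-3-[(2E)-3-{[(1S)-1-phenylethyl]oxy}prop-2-enoyl]phenyl}-2H-pyran-2-one | C[C@H](O/C=C/C(=O)c1c(C)c(-c2cc(OCc3ccccc3)cc(=O)o2)c(-c2ccccc2)cc1OCc1ccccc1)c1ccccc1 | intermediate
21 | lithium o-quinodimethane dienolate of 20: lithium (2E)-1-{6-(benzyloxy)-3-[4-(benzyloxy)-2-oxo-2H-pyran-6-yl]-2-methylidene-4-phenylcyclohexa-3,5-dien-1-ylidene}-3-{[(1S)-1-phenylethyl]oxy}prop-2-en-1-olate | [Li]OC(/C=C/O[C@@H](C)c1ccccc1)=C1C(=C)C(-c2cc(OCc3ccccc3)cc(=O)o2)=C(-c2ccccc2)C=C1OCc1ccccc1 | intermediate (not isolated)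
22 | lithium enolate of 23: lithium (3S)-8-(benzyloxy)-5-[4-(benzyloxy)-2-oxo-2H-pyran-6-yl]-6-phenyl-3-{[(1S)-1-phenylethyl]oxy}-3,4-dihydronaphthalen-1-olate | [Li]OC1=C[C@@H](O[C@@H](C)c3ccccc3)Cc2c1c(OCc1ccccc1)cc(-c1ccccc1)c2-c1cc(OCc2ccccc2)cc(=O)o1 | intermediate (not isolated)
23 | (3S)-8-(benzyloxy)-5-[4-(benzyloxy)-2-oxo-2H-pyran-6-yl]-6-phenyl-3-{[(1S)-1-phenylethyl]oxy}-3,4-dihydronaphthalen-1(2H)-one | O=C1C[C@@H](O[C@@H](C)c3ccccc3)Cc2c1c(OCc1ccccc1)cc(-c1ccccc1)c2-c1cc(OCc2ccccc2)cc(=O)o1 | intermediate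
24 | wailupemycin F, (3S)-3,8-dihydroxy-5-(4-hydroxy-2-oxo-2H-pyran-6-yl)-6-phenyl-3,4-dihydronaphthalen-1(2H)-one | O=C1C[C@@H](O)Cc2c1c(O)cc(-c1ccccc1)c2-c1cc(O)cc(=O)o1 | target

**Step count and risks**

Total steps: 13. Longest linear sequence: 13 steps (1 to 24; 2, 4, 11 and 19 are bought).

Steps most likely to fail:

1. Step 12 (Proposed new method). The cyclised lithium enolate may expel lithium (S)-1-phenylethoxide (E1cB) and aromatise to the 1-naphthol before it is protonated. Facial discrimination by the acyclic auxiliary may also be modest, because rotation about C3–O exposes the other face; the sense predicted by the conformer model may even be reversed, in which case the equally available (R)-alcohol would be used. The fallback uses known reaction types (α-bromination of a β-dicarbonyl enol; tin hydride radical translocation followed by 6-endo cyclisation onto the oxygen-bearing carbon of a β-alkoxy enone); it sets out from 17 and comes back at 24. NBS (CH2Cl2, 0 °C) would brominate the enol carbon C2 of 17 to give 4-(benzyloxy)-6-{4-(benzyloxy)-3-(2-bromo-3-hydroxyprop-2-enoyl)-2-methyl-6-phenylphenyl}-2H-pyran-2-one F1. Tosylation as in step 10 would give the bromo enol tosylate F2, and exchange as in step 11 with F6, the 1-phenylethanol enantiomer that delivers the 3S product in the radical cyclisation, would give the α-bromo-β-(1-phenylethoxy) enone F3. Slow addition of Bu3SnH with AIBN (benzene, 80 °C) would generate the C2 vinyl radical, which takes a hydrogen atom from the C4 methyl group (1,5-transfer); the benzylic radical would then add 6-endo to C3 of the regenerated alkoxy enone, and the α-keto radical is reduced by the stannane to F7, which would be hydrogenolysed to 24 as in step 13. No enolate is formed, so the alkoxide cannot be eliminated; the auxiliary still biases the face and the C3 epimers remain separable diastereomers.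

2. Step 13. The pyranone C5=C6 bond or the aryl ketone may be hydrogenated, the secondary 1-phenylethyl ether may be cleaved too slowly, and the β-hydroxy ketone may dehydrate to the naphthol on the catalyst. The fallback sets out from 23 and comes back at 24 without a new compound (F0): Lewis-acid ether cleavage with a cation scavenger (BCl3, pentamethylbenzene, CH2Cl2, −78 °C, MeOH quench) would remove both benzyl groups and ionise the 1-phenylethyl ether at its benzylic carbon, so that the C3–O bond and its configuration stay intact.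

3. Step 3. Dehydrogenation may stop short or go on to oxidise the benzylic and ester-α positions, and the β-diketone may lose its acetyl group (retro-Claisen) on heating. The fallback reaches the aromatic oxidation level by elimination instead of oxidation; it sets out from 4 (with 1) and comes back at 8. Compound 4 with triethyl orthoacetate and Ac2O (130 °C) would give 3-(1-ethoxyethylidene)pentane-2,4-dione F4. The sodium enolate of 1 (NaH, THF) would displace ethoxide by addition–elimination to give tert-butyl 4-acetyl-2-benzoyl-3-methyl-5-oxohex-2-enoate F5. On warming with DBU, F5 would undergo the same acetyl-CH3-to-benzoyl aldol condensation and tautomerise directly to 8.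

**Further compounds**

F1 | step 12 | 4-(benzyloxy)-6-{4-(benzyloxy)-3-(2-bromo-3-hydroxyprop-2-enoyl)-2-methyl-6-phenylphenyl}-2H-pyran-2-one (enol, E/Z mixture) | OC=C(Br)C(=O)c1c(C)c(-c2cc(OCc3ccccc3)cc(=O)o2)c(-c2ccccc2)cc1OCc1ccccc1
F2 | step 12 | 4-(benzyloxy)-6-{4-(benzyloxy)-3-[2-bromo-3-(tosyloxy)prop-2-enoyl]-2-methyl-6-phenylphenyl}-2H-pyran-2-one (E/Z mixture) | Cc1ccc(cc1)S(=O)(=O)OC=C(Br)C(=O)c1c(C)c(-c2cc(OCc3ccccc3)cc(=O)o2)c(-c2ccccc2)cc1OCc1ccccc1
F3 | step 12 | 4-(benzyloxy)-6-{4-(benzyloxy)-3-[2-bromo-3-(1-phenylethoxy)prop-2-enoyl]-2-methyl-6-phenylphenyl}-2H-pyran-2-one (E/Z mixture) | CC(OC=C(Br)C(=O)c1c(C)c(-c2cc(OCc3ccccc3)cc(=O)o2)c(-c2ccccc2)cc1OCc1ccccc1)c1ccccc1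
F0 | step 13 | none | none
F4 | step 3 | 3-(1-ethoxyethylidene)pentane-2,4-dione | CCOC(C)=C(C(C)=O)C(C)=O
F5 | step 3 | tert-butyl 4-acetyl-2-benzoyl-3-methyl-5-oxohex-2-enoate | CC(=O)C(C(C)=O)C(C)=C(C(=O)c1ccccc1)C(=O)OC(C)(C)C
F6 | step 12 | 1-phenylethanol (bought as a single enantiomer; the SMILES of F3, F6 and F7 omit the stereocentre of the auxiliary) | CC(O)c1ccccc1
F7 | step 12 | (3S)-8-(benzyloxy)-5-[4-(benzyloxy)-2-oxo-2H-pyran-6-yl]-6-phenyl-3-(1-phenylethoxy)-3,4-dihydronaphthalen-1(2H)-one | O=C1C[C@@H](OC(C)c3ccccc3)Cc2c1c(OCc1ccccc1)cc(-c1ccccc1)c2-c1cc(OCc2ccccc2)cc(=O)o1
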